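Remarks on the chemistry (assumptions):
- The antipode of the chromium ligand L* in step 9 is the one that delivers the aryl group to the Re face of the aldehyde. The sense of induction for aryl transfer is not established, so it would be fixed beforehand on an open-chain model pair.
- Organometallic species of catalytic cycles and metal alkoxides that are hydrolysed on work-up are treated as mechanism and carry no compound number.
- dmp = 2,9-dimethyl-1,10-phenanthroline. L* = N-[2-(4-isopropyl-4,5-dihydro-1,3-oxazol-2-yl)-6-methylphenyl]methanesulfonamide, single enantiomer.

## Analysis of the target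

The target (C28H24O6) is an 18-membered macrocyclic bis(bibenzyl) of the marchantin type, built from four benzene rings. Ring A is a 5-alkylpyrogallol whose terminal oxygen is arylated. Ring B is a 1,4-phenylene. Ring C is a 1-alkyl-2-aryloxy-3-hydroxybenzene. Ring D is a 1,3-phenylene. The rings are joined by two diaryl ether oxygens (A–O–B and C–O–D) and two two-carbon bridges (ring B–CαH(OH)–CβH2–ring C and ring D–CH2–CH2–ring A).

The only stereocentre is Cα, a secondary benzylic carbinol of (S) configuration (priorities OH > ring B > CβH2 > H). No second stereo element exists to relay from, so a reagent or catalyst must set it.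

Cα sits para to the A–O–B oxygen. This alcohol therefore ionises easily: acid would racemise it or dehydrate it to a stilbene, and hydrogenolysis conditions can cleave its C–O bond. The free pyrogallol and catechol units are air-sensitive, so the phenols must stay masked to the end and be released under neutral conditions.

Three things make the synthesis hard: closing the 18-membered ring, making the ring C ether (its oxygen is flanked by Cβ and a hydroxyl), and placing Cα with defined configuration inside the ring.

The strategy is tied to one feature: the bond between C4 of ring B (the carbon para to the A–O–B oxygen) and Cα lies in the macrocycle and ends at the stereocentre. Cutting it opens the ring and removes the stereocentre at once, leaving an aryl iodide on ring B and a CβH2–CHO arm on ring C. A second feature is used on the way: Cβ is ortho to the C–O–D oxygen, so a formyl group there can activate SNAr for the hindered ether and then become Cβ.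

## Retrosynthetic reasoning

**15 from 14.** Only the three phenols are unmasked. In 14 the ring A diol is a diphenylmethylene ketal and the ring C phenol a benzyl ether. Both tolerate carbonate, ylides, borane, palladium, copper, dilute acid and low-valent chromium, and both should fall in one neutral hydrogenolysis that leaves Cα untouched.

**14 from 13 (key disconnection).** The C4(ring B)–Cα bond is cut. This is the only cut that opens the 18-membered ring, removes the stereocentre and leaves two robust termini: an aryl iodide on the unhindered ring B and an aliphatic aldehyde on ring C. The forward reaction must close the ring by aryl addition to the aldehyde and choose the Re face. A Ni/Cr-mediated coupling with a chiral chromium ligand is asked to do both. A cut at Cα–Cβ would need an asymmetric benzyl addition, for which no general catalyst class exists. A cut at either ether or at the ethano bridge would leave the stereocentre as a separate problem.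

**13 from 12.** The arylacetaldehyde is too labile to carry, so it is held as a methyl enol ether. This survives base, borane, palladium and copper and is released by dilute acid just before the ring closure.

**12 from 10 and 11.** The A–O–B ether is cut at the ring B carbon. Ring B arrives as the boronic acid 11 with its iodide already in place, by copper-mediated oxidative O-arylation of the free ring A phenol of 10. This is done after the palladium step so that the C–I bond never meets zerovalent palladium.

**10 from 8 and 5, via 9.** The ethano bridge is cut at the CH2–ring D bond. Hydroboration of the ring A styrene 8 gives the alkylborane 9, and B-alkyl Suzuki–Miyaura coupling with the ring D bromide of 5 forms the bridge directly at the saturated level. No stilbene has to be hydrogenated in the presence of an enol ether, a benzyl ether or a halide.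

**5 from 4, 4 from 2 and 3, 2 from 1.** The hindered C–O–D ether is cut at the ring C carbon. In 2 the fluoride is ortho to a formyl group, so the phenoxide of 3 can displace it by SNAr. The same formyl carbon then becomes Cβ by one-carbon Wittig homologation to 5. Benzylation of 1 gives 2.

**8 from 7 from 6.** The ring A diol is protected as a ketal, which can only span two neighbouring oxygens of 6. This leaves exactly one terminal phenol free (7). Methylenation of the aldehyde gives the styrene 8.

## Alternatives that were turned down

**Alternative 1:** the textbook route. Both ethers are made by SNAr. The B–C two-carbon unit is built early in open-chain form and its ketone reduced by asymmetric transfer hydrogenation. The ring is closed last at the ethano bridge by intramolecular Wittig olefination to the macrocyclic stilbene A1, followed by hydrogenation.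
- The ring closure builds neither the stereocentre nor a difficult bond.
- Four benzylic carbons at the aldehyde or phosphonium level must be told apart, which costs protection and redox steps; the estimate is well above the ten steps used here.
- The stilbene of A1 must be saturated beside a hydrogenolysis-prone carbinol and benzyl-type protecting groups.

**Alternative 2:** ring closure at the A–O–B ether. The phenoxide of the seco fluoro ketone A2 would displace a fluoride para to the keto group. Asymmetric transfer hydrogenation of the ring carbonyl would then lead to 14.
- The methylene between the carbonyl and ring C in A2 is acidic. Under the carbonate conditions its enolate would switch off the activation of the fluoride and open aldol and O-arylation channels.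
- A2 needs its own C–C bond construction for the aryl benzyl ketone.
- The stereocentre would still cost a separate operation.

**Alternative 3:** ring contraction. A 19-membered dibenzyl ether A3 (ring B–CH2–O–CH2–ring C, from a simple macro-etherification) would undergo a [1,2]-Wittig rearrangement to form the Cα–Cβ bond and the carbinol in one step.
- The carbanion must form at the ring B methylene. That ring is para-oxygenated and so less acidic than the ring C methylene, which has an ortho aryloxy group. The regioisomeric carbinol is the likely product.
- The diaryl ethers invite competing ortho-lithiation.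
- The shift goes through a radical pair, so the configuration at Cα would not be under reliable control.

Key step: step 9

## Route

Step 1
Reactants: 1 2-fluoro-3-hydroxybenzaldehyde
Product: 2 3-(benzyloxy)-2-fluorobenzaldehyde
Conditions: BnBr, K2CO3, DMF, rt
Reagents that add atoms: benzyl bromide, BrCc1ccccc1
Why: Williamson O-alkylation of the only acidic OH; the aldehyde and the aryl fluoride are inert to carbonate at room temperature.

Step 2
Reactants: 2 3-(benzyloxy)-2-fluorobenzaldehyde; 3 3-bromophenol
Product: 4 3-(benzyloxy)-2-(3-bromophenoxy)benzaldehyde
Conditions: K2CO3, DMF, 120 °C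
Reagents that add atoms: none
Why: SNAr: the phenoxide of 3 displaces the fluoride ortho to the formyl group through a Meisenheimer complex, which builds the hindered C–O–D ether; the C–Br bond of 3 is not activated and should stay.

Step 3
Reactants: 4 3-(benzyloxy)-2-(3-bromophenoxy)benzaldehyde
Product: 5 1-(benzyloxy)-2-(3-bromophenoxy)-3-(2-methoxyethenyl)benzene (E/Z mixture)
Conditions: MeOCH2PPh3Cl, KOtBu, THF, 0 °C to rt
Reagents that add atoms: (methoxymethyl)triphenylphosphonium chloride, COC[P+](c1ccccc1)(c1ccccc1)c1ccccc1.[Cl-]
Why: Wittig olefination with the methoxymethylene ylide adds the future Cα as an enol ether; both alkene isomers are the same latent arylacetaldehyde, and the enol ether is stable to the base, borane, palladium and copper of steps 6 and 7.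

Step 4
Reactants: 6 3,4,5-trihydroxybenzaldehyde
Product: 7 7-hydroxy-2,2-diphenyl-1,3-benzodioxole-5-carbaldehyde
Conditions: Ph2CCl2, Ph2O, 175 °C
Reagents that add atoms: dichlorodiphenylmethane, ClC(Cl)(c1ccccc1)c1ccccc1
Why: Catechol ketalisation with a gem-dichloride; only two neighbouring hydroxyls can be bridged and the two possible pairs are equivalent by symmetry, so one ketal with one free terminal phenol should result.

Step 5
Reactants: 7 7-hydroxy-2,2-diphenyl-1,3-benzodioxole-5-carbaldehyde
Product: 8 6-ethenyl-2,2-diphenyl-1,3-benzodioxol-4-ol
Conditions: MePPh3Br (excess), KOtBu (excess), THF, 0 °C to rt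
Reagents that add atoms: methyltriphenylphosphonium bromide, C[P+](c1ccccc1)(c1ccccc1)c1ccccc1.[Br-]
Why: Wittig methylenation; the first equivalent of base makes the phenoxide, which is meta to the formyl group and should not shut down its electrophilicity.

Step 6
Reactants: 8 6-ethenyl-2,2-diphenyl-1,3-benzodioxol-4-ol; 5 1-(benzyloxy)-2-(3-bromophenoxy)-3-(2-methoxyethenyl)benzene
Product: 10 6-[2-(3-{2-(benzyloxy)-6-(2-methoxyethenyl)phenoxy}phenyl)ethyl]-2,2-diphenyl-1,3-benzodioxol-4-ol, via alkylborane 9 (not isolated)
Conditions: 9-BBN (excess), THF, 0 °C to rt; then aq. K3PO4; then 5, Pd(dppf)Cl2 (cat.), DMF, 60 °C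
Reagents that add atoms: 9-borabicyclo[3.3.1]nonane (9-BBN), B1C2CCCC1CCC2 (its boron stays in intermediate 9 only; it leaves one hydrogen in 10)
Why: Anti-Markovnikov hydroboration of the styrene, then B-alkyl Suzuki–Miyaura coupling with the aryl bromide, forms the ring A–CH2–CH2–ring D bridge at the saturated level. The phenol is carried through 9 as its borinate, and the aqueous base destroys residual B–H before 5 is added, so the enol ether is not hydroborated.

Step 7
Reactants: 10 6-[2-(3-{2-(benzyloxy)-6-(2-methoxyethenyl)phenoxy}phenyl)ethyl]-2,2-diphenyl-1,3-benzodioxol-4-ol; 11 (4-iodophenyl)boronic acid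
Product: 12 6-[2-(3-{2-(benzyloxy)-6-(2-methoxyethenyl)phenoxy}phenyl)ethyl]-4-(4-iodophenoxy)-2,2-diphenyl-1,3-benzodioxole (E/Z mixture)
Conditions: Cu(OAc)2 (cat.), pyridine, 4 Å MS, CH2Cl2, O2 (1 atm), rt
Reagents that add atoms: none
Why: Chan–Lam oxidative O-arylation forms the A–O–B ether at room temperature; no low-valent metal able to insert into C–I is present, so ring B should arrive with its iodide intact.

Step 8
Reactants: 12 6-[2-(3-{2-(benzyloxy)-6-(2-methoxyethenyl)phenoxy}phenyl)ethyl]-4-(4-iodophenoxy)-2,2-diphenyl-1,3-benzodioxole
Product: 13 [3-(benzyloxy)-2-(3-{2-[7-(4-iodophenoxy)-2,2-diphenyl-1,3-benzodioxol-5-yl]ethyl}phenoxy)phenyl]acetaldehyde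
Conditions: 2 M aq. HCl, THF, rt to 40 °C; crude product used at once
Reagents that add atoms: water, O
Why: Acid-catalysed enol ether hydrolysis (C-protonation, hemiacetal, loss of methanol) releases the arylacetaldehyde; the catechol ketal and the benzyl ether need stronger acid and should survive.

Step 9
Reactants: 13 [3-(benzyloxy)-2-(3-{2-[7-(4-iodophenoxy)-2,2-diphenyl-1,3-benzodioxol-5-yl]ethyl}phenoxy)phenyl]acetaldehyde
Product: 14 (S)-configured macrocyclic alcohol, i.e. the target with the two ring A hydroxyls as diphenylmethylene ketal and the ring C hydroxyl as benzyl ether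
Conditions: CrCl2 (0.3 equiv), L* (0.33 equiv), 1,8-bis(dimethylamino)naphthalene (0.33 equiv), NiCl2(dmp) (0.05 equiv), Mn powder, Cp2ZrCl2, LiCl, MeCN, rt, 13 added by syringe pump (final 2 mM); aq. NaHCO3 work-up
Reagents that add atoms: none
Why: Proposed new method: a catalytic enantioselective Ni/Cr-mediated (Nozaki–Hiyama–Kishi) aryl iodide–aldehyde coupling run as a macrocyclisation. Mechanism: zerovalent nickel (from NiCl2(dmp) and Mn) inserts into the C–I bond of ring B, the aryl group passes to trivalent chromium bound to the deprotonated oxazoline–sulfonamide L*, and this arylchromium adds to the aldehyde through a four-centred transition state; Cp2ZrCl2 takes over the alkoxide and Mn returns chromium to the divalent state. Closest known reaction types: the catalytic asymmetric Ni/Cr coupling of alkenyl iodides with aldehydes under this ligand class, which has served for macrocyclic ring closure, and the non-asymmetric Ni/Cr coupling of aryl iodides with aldehydes; an sp2 aryl–chromium bond should occupy the ligand pocket as an alkenyl–chromium bond does. Ring closure: the 18-membered ring is closed by C–C bond formation in an 18-exo-trig mode at the formyl carbon. Stereocentre: Cα is controlled by L* on chromium alone, since the substrate has no stereo element; aryl delivery to the Re face gives (S). Selectivity needed: cyclisation over oligomerisation (slow addition), aryl transfer over biaryl coupling (low nickel loading) and addition over enolisation (organochromium species are weakly basic). The substrate secures chemoselectivity by holding one unhindered aryl iodide and one aldehyde beside groups that arylchromium does not attack (ethers, ketal).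

Step 10
Reactants: 14 (S)-configured macrocyclic alcohol (ketal and benzyl ether)
Product: 15 target CNP0356934.1, (S)-configured macrocyclic tetraphenol
Conditions: H2 (1 atm), Pd/C, THF–MeOH, rt, under argon on work-up
Reagents that add atoms: none
Why: Hydrogenolysis cleaves the benzyl ether and both benzylic C–O bonds of the diphenylmethylene ketal; in neutral medium the secondary benzylic alcohol should neither ionise nor be cleaved at a comparable rate, so the (S) configuration is kept.

## Compound list

1 | 2-fluoro-3-hydroxybenzaldehyde | O=Cc1cccc(O)c1F | starting material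
2 | 3-(benzyloxy)-2-fluorobenzaldehyde | O=Cc1cccc(OCc2ccccc2)c1F | intermediate
3 | 3-bromophenol | Oc1cccc(Br)c1 | starting material
4 | 3-(benzyloxy)-2-(3-bromophenoxy)benzaldehyde | O=Cc1cccc(OCc2ccccc2)c1Oc1cccc(Br)c1 | intermediate
5 | 1-(benzyloxy)-2-(3-bromophenoxy)-3-(2-methoxyethenyl)benzene, E/Z mixture | COC=Cc1cccc(OCc2ccccc2)c1Oc1cccc(Br)c1 | intermediate
6 | 3,4,5-trihydroxybenzaldehyde | O=Cc1cc(O)c(O)c(O)c1 | starting material
7 | 7-hydroxy-2,2-diphenyl-1,3-benzodioxole-5-carbaldehyde | O=Cc1cc(O)c2c(c1)OC(c1ccccc1)(c1ccccc1)O2 | intermediate
8 | 6-ethenyl-2,2-diphenyl-1,3-benzodioxol-4-ol | C=Cc1cc(O)c2c(c1)OC(c1ccccc1)(c1ccccc1)O2 | intermediate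
9 | 9-{2-[7-(9-borabicyclo[3.3.1]nonan-9-yloxy)-2,2-diphenyl-1,3-benzodioxol-5-yl]ethyl}-9-borabicyclo[3.3.1]nonane (alkylborane, phenol as borinate) | C(Cc1cc(OB2C3CCCC2CCC3)c2c(c1)OC(c1ccccc1)(c1ccccc1)O2)B1C2CCCC1CCC2 | intermediate (not isolated)
10 | 6-[2-(3-{2-(benzyloxy)-6-(2-methoxyethenyl)phenoxy}phenyl)ethyl]-2,2-diphenyl-1,3-benzodioxol-4-ol, E/Z mixture | COC=Cc1cccc(OCc2ccccc2)c1Oc1cccc(CCc2cc(O)c3c(c2)OC(c2ccccc2)(c2ccccc2)O3)c1 | intermediate
11 | (4-iodophenyl)boronic acid | OB(O)c1ccc(I)cc1 | starting material
12 | 6-[2-(3-{2-(benzyloxy)-6-(2-methoxyethenyl)phenoxy}phenyl)ethyl]-4-(4-iodophenoxy)-2,2-diphenyl-1,3-benzodioxole, E/Z mixture | COC=Cc1cccc(OCc2ccccc2)c1Oc1cccc(CCc2cc(Oc3ccc(I)cc3)c3c(c2)OC(c2ccccc2)(c2ccccc2)O3)c1 | intermediate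
13 | [3-(benzyloxy)-2-(3-{2-[7-(4-iodophenoxy)-2,2-diphenyl-1,3-benzodioxol-5-yl]ethyl}phenoxy)phenyl]acetaldehyde | O=CCc1cccc(OCc2ccccc2)c1Oc1cccc(CCc2cc(Oc3ccc(I)cc3)c3c(c2)OC(c2ccccc2)(c2ccccc2)O3)c1 | intermediate
14 | (S)-macrocyclic alcohol: target with ring A diol as diphenylmethylene ketal and ring C phenol as benzyl ether | C1(c2ccccc2)(c2ccccc2)Oc2cc3cc(c2O1)Oc1ccc(cc1)[C@@H](O)Cc1cccc(OCc2ccccc2)c1Oc1cccc(c1)CC3 | intermediate
15 | CNP0356934.1, (S)-configured macrocyclic bis(bibenzyl) tetraphenol with benzylic alcohol | Oc1cc2cc(c1O)Oc1ccc(cc1)[C@@H](O)Cc1cccc(O)c1Oc1cccc(c1)CC2 | target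

## Step count and risk

Total step count: 10. Longest linear sequence: 8 steps (1, 2, 3, 6, 7, 8, 9, 10 from compound 1).

**Step 9 (key step, proposed new method).** Two processes are most likely to go wrong.
- Poor facial selectivity: the ligand pocket has not been tested for an aryl–chromium bond.
- Slow ring closure at high dilution, which would let reduction of the C–I bond, biaryl coupling and self-condensation of the aldehyde compete.

Fallback with known chemistry: from 13, the Ni/Cr-mediated coupling without chiral ligand (excess CrCl2, catalytic NiCl2, DMSO–THF, high dilution) is a known reaction class for aryl iodides with aldehydes and for macrocyclisation. It should give the racemic macrocyclic alcohol F1. Oxidation with Dess–Martin periodinane would give the macrocyclic ketone F2. Asymmetric transfer hydrogenation with RuCl[(S,S)-TsDPEN](p-cymene) in HCO2H/Et3N should then return to 14, since this catalyst antipode gives the (S)-carbinol of aryl benzyl ketones. Material of low enantiomeric purity from step 9 can enter the same two operations.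

**Step 8.** Partial loss of the diphenylmethylene ketal under the acid, or self-condensation of the arylacetaldehyde before it is used, may erode the material.

Fallback: from 4, Wittig olefination with the ylide of [2-(trimethylsilyl)ethoxymethyl]triphenylphosphonium chloride would give the silylethyl enol ether F3. The sequence of steps 6 and 7 would carry it to the phenol F4 and the iodo diaryl ether F5. Fluoride (TBAF buffered with AcOH, THF, 0 °C) would then fragment the silylethyl group and release the aldehyde without acid, coming back at 13.

**Step 10.** Hydrogenolysis of the benzylic C–OH bond at Cα may compete, above all if the ketal cleaves slowly and long exposure is needed.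

Fallback: from 14, oxidation with Dess–Martin periodinane to the macrocyclic ketone F2, hydrogenolysis (H2, Pd/C) to the triphenolic macrocyclic ketone F6 with the carbinol masked as a carbonyl, and asymmetric transfer hydrogenation with RuCl[(S,S)-TsDPEN](p-cymene) in HCO2H/Et3N as the last operation, coming back at 15.

**Step 7.** Slow O-arylation of the phenol next to the ketal oxygen may leave it unreacted while the boronic acid is consumed by protodeboronation, oxidation and homocoupling.

Fallback: from 10, the roles at ring B are reversed in an Ullmann etherification with excess 1,4-diiodobenzene (CuI, N,N-dimethylglycine, Cs2CO3, dioxane, 90 °C, no oxidant). It comes back at 12 and makes no new compound.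

## Further compounds

F1 | step 9 | racemic macrocyclic alcohol (racemate of 14) | C1(c2ccccc2)(c2ccccc2)Oc2cc3cc(c2O1)Oc1ccc(cc1)C(O)Cc1cccc(OCc2ccccc2)c1Oc1cccc(c1)CC3
F2 | step 9 | macrocyclic ketone (ketal and benzyl ether in place) | C1(c2ccccc2)(c2ccccc2)Oc2cc3cc(c2O1)Oc1ccc(cc1)C(=O)Cc1cccc(OCc2ccccc2)c1Oc1cccc(c1)CC3
F3 | step 8 | 1-(benzyloxy)-2-(3-bromophenoxy)-3-{2-[2-(trimethylsilyl)ethoxy]ethenyl}benzene, E/Z mixture | C[Si](C)(C)CCOC=Cc1cccc(OCc2ccccc2)c1Oc1cccc(Br)c1
F4 | step 8 | silylethyl enol ether analogue of 10 (free ring A phenol), E/Z mixture | C[Si](C)(C)CCOC=Cc1cccc(OCc2ccccc2)c1Oc1cccc(CCc2cc(O)c3c(c2)OC(c2ccccc2)(c2ccccc2)O3)c1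
F5 | step 8 | silylethyl enol ether analogue of 12 (4-iodophenyl ether), E/Z mixture | C[Si](C)(C)CCOC=Cc1cccc(OCc2ccccc2)c1Oc1cccc(CCc2cc(Oc3ccc(I)cc3)c3c(c2)OC(c2ccccc2)(c2ccccc2)O3)c1
F6 | step 10 | triphenolic macrocyclic ketone | Oc1cc2cc(c1O)Oc1ccc(cc1)C(=O)Cc1cccc(O)c1Oc1cccc(c1)CC2
F0 | step 7 | none | none
A1 | alternative 1 | (S)-macrocyclic stilbene (ring A–CH=CH–ring D) with ketal and benzyl ether | C1(c2ccccc2)(c2ccccc2)Oc2cc3cc(c2O1)Oc1ccc(cc1)[C@@H](O)Cc1cccc(OCc2ccccc2)c1Oc1cccc(c1)C=C3
A2 | alternative 2 | seco fluoro ketone with free ring A phenol | O=C(Cc1cccc(OCc2ccccc2)c1Oc1cccc(CCc2cc(O)c3c(c2)OC(c2ccccc2)(c2ccccc2)O3)c1)c1ccc(F)cc1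
A3 | alternative 3 | 19-membered macrocyclic dibenzyl ether (ring B–CH2–O–CH2–ring C) | C1(c2ccccc2)(c2ccccc2)Oc2cc3cc(c2O1)Oc1ccc(cc1)COCc1cccc(OCc2ccccc2)c1Oc1cccc(c1)CC3
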